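**A quick number.** A catalyst comes back after each turn, so the amount at work stays constant through a run unless something removes it for good. I look for that amount first, and your hunch about the protic impurity gets its answer on the way.

| flask | substrate | partner | protic impurity | free catalyst | stray impurity | remark | time |
|---|---|---|---|---|---|---|---|
| gamma | 10 mM | 11 mM (in portions, 4) | 0.27 mM | 1 mM | 0.35 mM | run made earlier; portions every 3.0 min |  |
| epsilon | 10 mM | 11 mM (in portions, 4) | 0.78 mM | 1 mM | 0.35 mM | run made earlier; portions every 3.0 min |  |
| beta | 10 mM | 11 mM (in portions, 4) | 0.20 mM | 1 mM | 0.79 mM | run made earlier; portions every 3.0 min |  |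
| Monday's | 10 mM | 11.0 mM (in portions, 4) | 0.200 mM | 1.0 mM | 0.35 mM | the portions of partner follow each other after 3.0 min, the first at the start | 12 min |
| Tuesday's | 10 mM | 11.0 mM (in portions, 4) | 0.200 mM | 0.50 mM | 1.0 mM | the portions of partner follow each other after 3.0 min, the first at the start | 12 min |
| Friday's | 10 mM | 11.0 mM (in portions, 4) | 0.200 mM | 0.50 mM | 0.35 mM | the portions of partner follow each other after 1.0 min, the first at the start | 12 min |
| Sunday's | 10 mM | 11.0 mM (in portions, 4) | 0.200 mM | 1.0 mM | 0.35 mM | the portions of partner follow each other after 5.0 min, the first at the start | 12 min |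
| Wednesday's | 40 mM | 15.0 mM (in portions, 4) | 0.200 mM | 2.0 mM | 0.35 mM | the portions of partner follow each other after 3.0 min, the first at the start | 12 min |
| Thursday's | 10 mM | 30.0 mM (in portions, 4) | 0.600 mM | 1.0 mM | 0.35 mM | the portions of partner follow each other after 3.0 min, the first at the start | 12 min |

| run | time / min | product / % | substrate / % |
|---|---|---|---|
| gamma | 1.00 | 5.1 | 95.8 |
| gamma | 1.50 | 5.7 | 94.8 |
| gamma | 2.50 | 10.3 | 88.3 |
| gamma | 4.00 | 17.3 | 81.1 |
| gamma | 8.00 | 40.2 | 60.1 |
| gamma | 12.0 | 66.1 | 34.0 |
| epsilon | 2.00 | 7.3 | 93.1 |
| epsilon | 4.00 | 13.6 | 85.3 |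
| epsilon | 6.00 | 23.6 | 74.4 |
| epsilon | 8.00 | 37.2 | 62.6 |
| epsilon | 10.0 | 49.5 | 47.6 |
| epsilon | 12.0 | 63.5 | 35.3 |
| beta | 1.00 | 1.0 | 98.9 |
| beta | 2.00 | 0.6 | 94.9 |
| beta | 3.00 | 3.1 | 95.0 |
| beta | 6.00 | 9.6 | 89.0 |
| beta | 12.0 | 32.3 | 69.2 |

(each reading ± 1 percentage point)

- percentages count the whole charge, also what has not yet gone in
- no earlier run changes the charge of free catalyst; that part of a forecast is a guess

- the flasks put in order of amount of product, in percent of the substrate charged, best first, at 12 min (Monday's / Tuesday's / Friday's / Sunday's / Wednesday's / Thursday's)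
- the amount of product, in percent of the substrate charged of the flask you put first, at 12 min
- the amount of product, in percent of the substrate charged of the flask you put last, at 12 min

**Your hunch.** Epsilon, with 0.78 mM of protic impurity, gives 63.5% at 12.0 min, and gamma, with 0.27 mM, gives 66.1%. That gap of 2.6 percentage points stands against a scatter of 1 point, so I set the protic impurity aside as a brake on the rate and count it against the partner.

**Working catalyst.** The stray impurity looks different. Beta, with 0.79 mM of it, has 3.1% of product by 3.00 min, while gamma, with 0.35 mM, has 10.3% by the earlier 2.50 min, so beta reads about a third of gamma. Free catalyst less stray impurity is 0.210 mM in beta and 0.650 mM in gamma, again a third. So I read the stray impurity as a catalyst poison, taking free catalyst one for one. Monday's then keeps 0.650 mM of working catalyst, the charge of free catalyst minus the charge of stray impurity. I scale the rate with this and with the partner on hand. No earlier run changes the free catalyst, so that part is a guess.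

**The flasks.** Thursday's also keeps 0.650 mM, with 30.0 mM of partner against Monday's 11.0 mM. Sunday's keeps 0.650 mM too, but its last portion falls due at 15.0 min, later than 12 min. Wednesday's has 1.65 mM, yet partner is its limiting reagent: partner less protic impurity allows 37.0% of its substrate. Friday's has 0.150 mM. Tuesday's comes to −0.500 mM, below zero.

**The forecast.** My forecast, resting on “the stray impurity kills catalyst one for one”, is Thursday's > Monday's > Sunday's > Wednesday's > Friday's > Tuesday's, with 97% for the first and 0.5% for the last.

**The result.** The flasks come out as Thursday's > Monday's > Sunday's > Wednesday's > Friday's > Tuesday's, with 99.4% for the first and 0.0184% for the last.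

    catalyst intermediate B → free catalyst + product (k = 0.0886 /s)
    substrate + catalyst intermediate A → catalyst intermediate B (k = 41.0 /M/s)
    partner + protic impurity → quenched reagent (k = 432 /M/s)
    free catalyst + stray impurity → spent catalyst (k = 5910 /M/s)
    partner + free catalyst ⇌ catalyst intermediate A (K = 190 /M, k = 6.29 /M/s)

**One reason.** Tuesday's subtraction gave −0.500 mM, and at 12.0 min its spent catalyst stands at 100% of the catalyst charged. Tuesday's product is 0.0184% with the reaction of free catalyst and stray impurity and 58.1% without it, so that reaction is the main reason for the low figure. Thursday's neighbour with 0.40 mM of free catalyst has 0.0500 mM of working catalyst, and it ends with spent catalyst at 87.5% of the catalyst charged and product at 14.2%.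

The earlier runs and the new flask are calculated with constants of no real substance, noise included.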